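Assumption: the target SMILES has no stereocentres (the molecule is achiral), so "single enantiomer" means the compound itself and no stereocontrol is needed.

**Retrosynthetic overview**
1. Target 16 ⇐ hydrogenolysis of the 3,4'-di-O-benzyl 8-acetate 15 ⇐ copper-catalysed para C8–H acetoxylation of the chelated 5-hydroxyflavone 14 (new reaction; forms the C8–OAc bond without any 8-O protecting group).
2. 14 ⇐ acid-mediated MOM removal and cyclodehydration of the 2-benzyloxy-1,3-diketone 13. This is the only ring formed (pyranone C ring); the A and B rings come from benzenoid starting materials.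
3. 13 ⇐ Pd-catalysed three-component carbonylative α-arylation (key coupling): aryl iodide 5 + CO (becomes C4) + ketone 12 (C2, C3 and the B ring).
4. 5 ⇐ resorcinol via MOM protection, ortho-lithiation/iodination, Ir-catalysed C–H borylation/oxidation and O-methylation. The A ring is symmetric, so 5-OH/7-OMe differentiation is automatic on ring closure.
5. 12 ⇐ 4-bromophenol (aryl Grignard) + Weinreb amide 11 (from benzyl alcohol and bromoacetic acid).

**Route**

Step 1
Reactants: 1 resorcinol
Product: 2 1,3-bis(methoxymethoxy)benzene
Conditions: MOMCl (2.5 equiv), i-Pr2NEt (3 equiv), CH2Cl2, 0 °C → rt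
Reagents that add atoms: chloromethyl methyl ether, COCCl
Why: Standard phenol O-alkylation (MOM acetal protection), giving groups that direct the lithiation in step 2 and are acid-labile for step 10.

Step 2
Reactants: 2 1,3-bis(methoxymethoxy)benzene
Product: 3 2-iodo-1,3-bis(methoxymethoxy)benzene
Conditions: n-BuLi (1.1 equiv), THF, 0 °C → rt; then I2, −78 °C → rt
Reagents that add atoms: iodine, II
Why: Directed ortho-metalation at the doubly activated C2 between the two OMOM groups followed by iodine quench; the substrate is symmetric, so one regioisomer forms.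

Step 3
Reactants: 3 2-iodo-1,3-bis(methoxymethoxy)benzene
Product: 4 4-iodo-3,5-bis(methoxymethoxy)phenol
Conditions: [Ir(OMe)(cod)]2 (1.5 mol %), dtbpy (3 mol %), B2pin2 (0.7 equiv), THF, 70 °C; then 30% H2O2, aq NaOH, 0 °C → rt (one pot)
Reagents that add atoms: hydrogen peroxide, OO (B2pin2 leaves no atoms in the product)
Why: Sterically controlled Ir-catalysed aromatic C–H borylation reacts at C5, the only C–H with no ortho substituent (aryl halides are tolerated), and oxidation of the ArBpin gives the phenol.

Step 4
Reactants: 4 4-iodo-3,5-bis(methoxymethoxy)phenol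
Product: 5 2-iodo-5-methoxy-1,3-bis(methoxymethoxy)benzene
Conditions: MeI (1.5 equiv), K2CO3, acetone, 50 °C
Reagents that add atoms: iodomethane, CI
Why: Williamson O-methylation of the only free phenol installs the future 7-OMe; MOM ethers and the C–I bond are inert.

Step 5
Reactants: 6 4-bromophenol
Product: 7 1-(benzyloxy)-4-bromobenzene
Conditions: BnBr (1.1 equiv), K2CO3, acetone, reflux
Reagents that add atoms: benzyl bromide, BrCc1ccccc1
Why: Williamson benzylation protects the future 4'-OH as an ether stable to Grignard, Pd/CO, acid and oxidant, and removable by hydrogenolysis.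

Step 6
Reactants: 8 benzyl alcohol; 9 bromoacetic acid
Product: 10 2-(benzyloxy)acetic acid
Conditions: NaH (2.3 equiv), THF, 0 °C → reflux; H3O+ work-up
Reagents that add atoms: none
Why: Williamson ether synthesis (benzyl alkoxide SN2 on the bromoacetate salt); the ether oxygen becomes O-3 of the flavonol.

Step 7
Reactants: 10 2-(benzyloxy)acetic acid
Product: 11 2-(benzyloxy)-N-methoxy-N-methylacetamide
Conditions: CDI (1.1 equiv), CH2Cl2, rt; then MeNH(OMe)·HCl, rt
Reagents that add atoms: N,O-dimethylhydroxylamine hydrochloride, CNOC.Cl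
Why: Amide coupling via the acyl imidazolide gives the Weinreb amide.

Step 8
Reactants: 7 1-(benzyloxy)-4-bromobenzene; 11 2-(benzyloxy)-N-methoxy-N-methylacetamide
Product: 12 2-(benzyloxy)-1-[4-(benzyloxy)phenyl]ethan-1-one
Conditions: 7, Mg, THF (ArMgBr); then 11, THF, 0 °C; aq NH4Cl
Reagents that add atoms: none
Why: Weinreb ketone synthesis; the chelated tetrahedral intermediate stops at the ketone.

Step 9
Reactants: 5 2-iodo-5-methoxy-1,3-bis(methoxymethoxy)benzene; 12 2-(benzyloxy)-1-[4-(benzyloxy)phenyl]ethan-1-one (1.3 equiv)
Product: 13 2-(benzyloxy)-1-[4-(benzyloxy)phenyl]-3-[4-methoxy-2,6-bis(methoxymethoxy)phenyl]propane-1,3-dione (racemic, enolisable C2; this centre is destroyed in step 10)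
Conditions: Pd(dba)2 (5 mol %), Xantphos (6 mol %), CO (balloon), K3PO4 (3 equiv), 1,4-dioxane, 80 °C
Reagents that add atoms: carbon monoxide, [C-]#[O+]
Why: Pd-catalysed carbonylative α-arylation of a ketone (oxidative addition, CO insertion to the aroyl-Pd, C-acylation of the ketone enolate) forms C4a–C4 and C4–C3 in one step; the di-ortho-substituted iodide disfavours direct non-carbonylative arylation.

Step 10
Reactants: 13 the 1,3-diketone from step 9
Product: 14 3-(benzyloxy)-2-[4-(benzyloxy)phenyl]-5-hydroxy-7-methoxy-4H-chromen-4-one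
Conditions: 3 M HCl, MeOH–THF (1:1), 55 °C
Reagents that add atoms: none
Why: Acid cleaves both MOM acetals and drives cyclodehydration of the o-hydroxyaryl 1,3-diketone (the ring-closing step of a Baker–Venkataraman flavone synthesis); the two phenols are equivalent, so only one flavone forms, with free 5-OH and 7-OMe.

Step 11
Reactants: 14 3-(benzyloxy)-2-[4-(benzyloxy)phenyl]-5-hydroxy-7-methoxy-4H-chromen-4-one
Product: 15 3-(benzyloxy)-2-[4-(benzyloxy)phenyl]-5-hydroxy-7-methoxy-4-oxo-4H-chromen-8-yl acetate
Conditions: Cu(OAc)2 (10 mol %), PhI(OAc)2 (1.15 equiv, slow addition), AcOH–MeCN (1:3), 4 Å MS, 40 °C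
Reagents that add atoms: (diacetoxyiodo)benzene, CC(=O)OI(OC(C)=O)c1ccccc1 (acetoxy group, in exchange with the AcOH co-solvent, CC(=O)O)
Why: Proposed new method: Cu(II) binds the 4-keto-5-phenolate as an acac-like chelate, PhI(OAc)2 oxidises this to a Cu-bound phenoxyl/phenoxonium species with positive character at C8 (para to O-5), acetate adds there and tautomerisation re-aromatises to the 8-acetate, which is a poorer donor and resists a second oxidation under anhydrous conditions; the closest known reactions are the Cu-catalysed remote C5–H functionalisation of 8-amidoquinolines via chelate single-electron oxidation, the Elbs persulfate para-hydroxylation of 5-hydroxyflavones (which fixes the same C8 site) and iodine(III) para-acetoxylation of phenols.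

Step 12
Reactants: 15 the dibenzyl 8-acetate from step 11
Product: 16 3,5-dihydroxy-2-(4-hydroxyphenyl)-7-methoxy-4-oxo-4H-chromen-8-yl acetate (pollenitin 8-acetate)
Conditions: H2 (1 atm), 10% Pd/C, EtOAc–THF, rt
Reagents that add atoms: none
Why: Neutral hydrogenolysis cleaves both O-benzyl groups; the aryl acetate and the tetrasubstituted C2=C3 bond are untouched, no alcohol solvent is present to transesterify, and the acetate cannot migrate because its neighbours are 7-OMe and the ring oxygen.

**Compound list**
1 | resorcinol | Oc1cccc(O)c1 | starting material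
2 | 1,3-bis(methoxymethoxy)benzene | COCOc1cccc(OCOC)c1 | intermediate
3 | 2-iodo-1,3-bis(methoxymethoxy)benzene | COCOc1cccc(OCOC)c1I | intermediate
4 | 4-iodo-3,5-bis(methoxymethoxy)phenol | COCOc1cc(O)cc(OCOC)c1I | intermediate
5 | 2-iodo-5-methoxy-1,3-bis(methoxymethoxy)benzene | COCOc1cc(OC)cc(OCOC)c1I | intermediate
6 | 4-bromophenol | Oc1ccc(Br)cc1 | starting material
7 | 1-(benzyloxy)-4-bromobenzene | Brc1ccc(OCc2ccccc2)cc1 | intermediate
8 | benzyl alcohol | OCc1ccccc1 | starting material
9 | bromoacetic acid | OC(=O)CBr | starting material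
10 | 2-(benzyloxy)acetic acid | OC(=O)COCc1ccccc1 | intermediate
11 | 2-(benzyloxy)-N-methoxy-N-methylacetamide | CON(C)C(=O)COCc1ccccc1 | intermediate
12 | 2-(benzyloxy)-1-[4-(benzyloxy)phenyl]ethan-1-one | O=C(COCc1ccccc1)c1ccc(OCc2ccccc2)cc1 | intermediate
13 | 2-(benzyloxy)-1-[4-(benzyloxy)phenyl]-3-[4-methoxy-2,6-bis(methoxymethoxy)phenyl]propane-1,3-dione (racemic) | COCOc1cc(OC)cc(OCOC)c1C(=O)C(OCc1ccccc1)C(=O)c1ccc(OCc2ccccc2)cc1 | intermediate
14 | 3-(benzyloxy)-2-[4-(benzyloxy)phenyl]-5-hydroxy-7-methoxy-4H-chromen-4-one | COc1cc(O)c2c(=O)c(OCc3ccccc3)c(-c3ccc(OCc4ccccc4)cc3)oc2c1 | intermediate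
15 | 3-(benzyloxy)-2-[4-(benzyloxy)phenyl]-5-hydroxy-7-methoxy-4-oxo-4H-chromen-8-yl acetate | COc1cc(O)c2c(=O)c(OCc3ccccc3)c(-c3ccc(OCc4ccccc4)cc3)oc2c1OC(C)=O | intermediate
16 | 3,5-dihydroxy-2-(4-hydroxyphenyl)-7-methoxy-4-oxo-4H-chromen-8-yl acetate (pollenitin 8-acetate; achiral) | COc1cc(O)c2c(=O)c(O)c(-c3ccc(O)cc3)oc2c1OC(C)=O | target

**Totals**
Total step count: 12.
Longest linear sequence: 8 (steps 1, 2, 3, 4, 9, 10, 11, 12), which is two thirds of the total; steps 5–8 run in parallel.

**Three steps most likely to fail, with fallbacks**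
1. Step 11 (proposed new Cu-catalysed C8–H acetoxylation). The risks are over-oxidation to the 5,8-quinone and competing attack at C6. Fallback with known chemistry: Elbs persulfate oxidation of 14 (K2S2O8, aq KOH/pyridine, rt; then HCl hydrolysis of the 8-sulfate) to the 5,8-dihydroxyflavone. Then acetylate the non-chelated 8-OH selectively (Ac2O 1.05 equiv, pyridine, 0 °C; the hydrogen-bonded 5-OH does not react) to reach 15, and finish with step 12.
2. Step 9 (carbonylative α-arylation with a di-ortho-substituted iodide and an α-alkoxy ketone). The risks are slow acyl transfer and O-acylation. Fallback: a Baker–Venkataraman route.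
   - Exchange the iodide of 5 for lithium (n-BuLi, −78 °C) and acylate with Weinreb amide 11 to give the aryl benzyloxymethyl ketone.
   - Remove the MOM groups (HCl/MeOH).
   - Aroylate both phenols with 4-(benzyloxy)benzoyl chloride, made from 7 (Mg, CO2; then (COCl)2).
   - Rearrange with KOH/pyridine, cyclise with AcOH/H2SO4, and cleave the residual 5-O-aroyl group with K2CO3/MeOH to give 14.
3. Step 3 (Ir C–H borylation in the presence of the C–I bond). The risk is partial deiodination or catalyst inhibition. Fallback: borylate, oxidise and methylate iodine-free 2 to give 1-methoxy-3,5-bis(methoxymethoxy)benzene, then introduce iodine afterwards by directed ortho-lithiation between the two OMOM groups (n-BuLi/TMEDA, then I2) to reach 5. Alternatively, use that aryllithium directly in the Baker–Venkataraman fallback above.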